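**Retrosynthetic overview**
- The target comes from acetylation of an (S)-2-aryl glycidol, made by Sharpless asymmetric epoxidation (L-(+)-DIPT) of a 2-arylallyl alcohol. The oxirane is the only ring formed (step 13); the benzene ring is bought.
- The three hydroxyls are told apart by MOM (phenol), PMB (C7–OH) and TBDPS (C10–OH). They are exchanged in the order PMB → isovalerate, MOM → angelate, then TBDPS off, so the base-labile aryl angelate is installed before the epoxide exists.
- The 2-arylallyl alcohol comes from DIBAL reduction of a 2-arylacrylate. Key C–C bond (C8–C9): intermolecular crossed aldol condensation of the tert-butyl arylacetate enolate with formaldehyde.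
- The arylacetate comes from Pd-catalysed Reformatsky arylation of an aryl bromide derived from methyl 4-bromo-3-hydroxybenzoate.

Assumption: the SMILES is read as the (R)-oxirane carrying a (Z)-2-methylbut-2-enoate (angelate); thymol numbering is used (C7 benzylic CH2O, C8 oxirane quaternary carbon, C9 oxirane CH2, C10 CH2OAc), and formaldehyde 8 is charged as paraformaldehyde.

**Route**

Step 1
Reactants: 1 methyl 4-bromo-3-hydroxybenzoate
Product: 2 methyl 4-bromo-3-(methoxymethoxy)benzoate
Conditions: MOMCl, i-Pr2NEt, CH2Cl2, 0 °C → rt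
Reagents that add atoms: chloromethyl methyl ether (MOMCl), COCCl
Why: O-alkylation (Williamson-type) of the acidic phenol gives a MOM acetal that is stable to hydride, base, Pd and DDQ in the steps that follow.

Step 2
Reactants: 2 methyl 4-bromo-3-(methoxymethoxy)benzoate
Product: 3 [4-bromo-3-(methoxymethoxy)phenyl]methanol
Conditions: DIBAL-H (2.5 eq), CH2Cl2, −78 → 0 °C; Rochelle salt work-up
Reagents that add atoms: none
Why: DIBAL-H ester reduction gives the benzylic alcohol while the aryl bromide and the acetal are inert at low temperature.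

Step 3
Reactants: 3 [4-bromo-3-(methoxymethoxy)phenyl]methanol
Product: 4 1-bromo-4-{[(4-methoxybenzyl)oxy]methyl}-2-(methoxymethoxy)benzene
Conditions: NaH, PMBCl, n-Bu4NI (cat.), DMF, 0 °C → rt
Reagents that add atoms: 4-methoxybenzyl chloride (PMBCl), COc1ccc(CCl)cc1
Why: Williamson etherification installs a PMB ether that survives the coupling, aldol and hydride steps and is later removed oxidatively, orthogonal to MOM and TBDPS.

Step 4
Reactants: 4 1-bromo-4-{[(4-methoxybenzyl)oxy]methyl}-2-(methoxymethoxy)benzene; 5 tert-butyl bromoacetate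
Product: 7 tert-butyl 2-[4-{[(4-methoxybenzyl)oxy]methyl}-2-(methoxymethoxy)phenyl]acetate, via Reformatsky reagent 6 (not isolated)
Conditions: Zn dust (TMSCl-activated), THF, 40 °C; then 4, Pd(dba)2 (2 mol %), Q-Phos (2 mol %), THF, rt → 50 °C
Reagents that add atoms: zinc, [Zn] (carried only by 6)
Why: Zinc insertion gives the Reformatsky reagent, and its Pd-catalysed Negishi-type α-arylation (Hartwig) runs under neutral conditions that tolerate the acetal and benzylic ether and stops at mono-arylation.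

Step 5
Reactants: 7 tert-butyl 2-[4-{[(4-methoxybenzyl)oxy]methyl}-2-(methoxymethoxy)phenyl]acetate; 8 formaldehyde (as paraformaldehyde)
Product: 10 tert-butyl 2-[4-{[(4-methoxybenzyl)oxy]methyl}-2-(methoxymethoxy)phenyl]prop-2-enoate, via β-hydroxy ester 9 (not isolated)
Conditions: (CH2O)n (3 eq), K2CO3 (2 eq), n-Bu4NI (10 mol %), toluene, 80 °C
Reagents that add atoms: none
Why: Crossed aldol condensation: the ester enolate adds to non-enolisable formaldehyde and the β-hydroxy ester loses water by E1cB under solid–liquid phase transfer, forging C8–C9 (the stereocentre of racemic 9 is destroyed on dehydration).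

Step 6
Reactants: 10 tert-butyl 2-[4-{[(4-methoxybenzyl)oxy]methyl}-2-(methoxymethoxy)phenyl]prop-2-enoate
Product: 11 2-[4-{[(4-methoxybenzyl)oxy]methyl}-2-(methoxymethoxy)phenyl]prop-2-en-1-ol
Conditions: DIBAL-H (2.5 eq), CH2Cl2, −78 → 0 °C; Rochelle salt work-up
Reagents that add atoms: none
Why: DIBAL-H reduces the enoate by 1,2-addition only, giving the 2-arylallyl alcohol without touching the alkene.

Step 7
Reactants: 11 2-[4-{[(4-methoxybenzyl)oxy]methyl}-2-(methoxymethoxy)phenyl]prop-2-en-1-ol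
Product: 12 tert-butyl({2-[4-{[(4-methoxybenzyl)oxy]methyl}-2-(methoxymethoxy)phenyl]prop-2-en-1-yl}oxy)diphenylsilane
Conditions: TBDPSCl, imidazole, CH2Cl2, rt
Reagents that add atoms: tert-butyl(chloro)diphenylsilane (TBDPSCl), CC(C)(C)[Si](Cl)(c1ccccc1)c1ccccc1
Why: Silylation of the primary allylic alcohol gives a TBDPS ether that is stable to DDQ, acylation and the MOM cleavage and is removed last under non-basic fluoride conditions.

Step 8
Reactants: 12 tert-butyl({2-[4-{[(4-methoxybenzyl)oxy]methyl}-2-(methoxymethoxy)phenyl]prop-2-en-1-yl}oxy)diphenylsilane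
Product: 13 [4-(3-{[tert-butyl(diphenyl)silyl]oxy}prop-1-en-2-yl)-3-(methoxymethoxy)phenyl]methanol
Conditions: DDQ (1.3 eq), CH2Cl2/pH 7 buffer (10:1), 0 °C → rt
Reagents that add atoms: none
Why: Oxidative PMB cleavage: DDQ abstracts hydride only from the electron-rich anisyl CH2 and the oxocarbenium ion is hydrolysed, leaving MOM, TBDPS and the alkene intact.

Step 9
Reactants: 13 [4-(3-{[tert-butyl(diphenyl)silyl]oxy}prop-1-en-2-yl)-3-(methoxymethoxy)phenyl]methanol
Product: 14 4-(3-{[tert-butyl(diphenyl)silyl]oxy}prop-1-en-2-yl)-3-(methoxymethoxy)benzyl 3-methylbutanoate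
Conditions: isovaleryl chloride, pyridine, CH2Cl2, 0 °C → rt
Reagents that add atoms: 3-methylbutanoyl chloride (isovaleryl chloride), CC(C)CC(Cl)=O
Why: Acylation of the only free hydroxyl with an acid chloride installs the C7 isovalerate.

Step 10
Reactants: 14 4-(3-{[tert-butyl(diphenyl)silyl]oxy}prop-1-en-2-yl)-3-(methoxymethoxy)benzyl 3-methylbutanoate
Product: 16 4-(3-{[tert-butyl(diphenyl)silyl]oxy}prop-1-en-2-yl)-3-hydroxybenzyl 3-methylbutanoate, via aryl trimethylsilyl ether 15 (not isolated)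
Conditions: TMSOTf (2 eq), 2,2′-bipyridyl (3 eq), MeCN, 0 °C → rt; then H2O
Reagents that add atoms: trimethylsilyl trifluoromethanesulfonate (TMSOTf), C[Si](C)(C)OS(=O)(=O)C(F)(F)F (its Me3Si group is carried only by 15)
Why: Fujioka MOM cleavage: the bipyridyl-buffered silyl triflate converts the aryl acetal to the aryl TMS ether without free acid, so the acid-sensitive α-substituted styrene, the ester and the TBDPS ether survive, and water then frees the phenol.

Step 11
Reactants: 16 4-(3-{[tert-butyl(diphenyl)silyl]oxy}prop-1-en-2-yl)-3-hydroxybenzyl 3-methylbutanoate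
Product: 17 2-(3-{[tert-butyl(diphenyl)silyl]oxy}prop-1-en-2-yl)-5-{[(3-methylbutanoyl)oxy]methyl}phenyl (2Z)-2-methylbut-2-enoate
Conditions: angelic acid, 2,4,6-Cl3C6H2COCl, Et3N, toluene, rt, 2 h; then 16, rt → 40 °C (no DMAP)
Reagents that add atoms: angelic acid [(2Z)-2-methylbut-2-enoic acid], C/C=C(/C)C(O)=O
Why: Yamaguchi-type mixed-anhydride esterification: the phenoxide attacks the unhindered angeloyl carbonyl, and leaving out nucleophilic catalysts avoids the addition–elimination that isomerises Z (angelate) to E (tiglate).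

Step 12
Reactants: 17 2-(3-{[tert-butyl(diphenyl)silyl]oxy}prop-1-en-2-yl)-5-{[(3-methylbutanoyl)oxy]methyl}phenyl (2Z)-2-methylbut-2-enoate
Product: 18 2-(3-hydroxyprop-1-en-2-yl)-5-{[(3-methylbutanoyl)oxy]methyl}phenyl (2Z)-2-methylbut-2-enoate
Conditions: HF·pyridine, THF/pyridine, 0 °C → rt
Reagents that add atoms: none
Why: Fluoride desilylation under mildly acidic conditions frees the allylic alcohol without generating an alkoxide, so the aryl ester neither cleaves nor migrates.

Step 13
Reactants: 18 2-(3-hydroxyprop-1-en-2-yl)-5-{[(3-methylbutanoyl)oxy]methyl}phenyl (2Z)-2-methylbut-2-enoate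
Product: 19 2-[(2S)-2-(hydroxymethyl)oxiran-2-yl]-5-{[(3-methylbutanoyl)oxy]methyl}phenyl (2Z)-2-methylbut-2-enoate
Conditions: Ti(OiPr)4 (10 mol %), L-(+)-DIPT (12 mol %), t-BuOOH (2 eq, decane), 4 Å MS, CH2Cl2, −20 °C; aq. FeSO4/tartaric acid work-up
Reagents that add atoms: tert-butyl hydroperoxide, CC(C)(C)OO
Why: Katsuki–Sharpless asymmetric epoxidation: the Ti–L-(+)-tartrate complex delivers oxygen to the same alkene face as in 2-methylallyl alcohol → (S)-2-methylglycidol, setting the quaternary centre as (S), while the electron-poor angelate alkene is not oxidised.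

Step 14
Reactants: 19 2-[(2S)-2-(hydroxymethyl)oxiran-2-yl]-5-{[(3-methylbutanoyl)oxy]methyl}phenyl (2Z)-2-methylbut-2-enoate
Product: 20 2-[(2R)-2-(acetoxymethyl)oxiran-2-yl]-5-{[(3-methylbutanoyl)oxy]methyl}phenyl (2Z)-2-methylbut-2-enoate
Conditions: Ac2O, pyridine, CH2Cl2, 0 °C
Reagents that add atoms: acetic anhydride, CC(=O)OC(C)=O
Why: O-acetylation of the primary alcohol touches no bond at the stereocentre; the descriptor changes from S to R only because CH2OAc now outranks the ring CH2.

**Compound list**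
1 | methyl 4-bromo-3-hydroxybenzoate | Oc1cc(C(=O)OC)ccc1Br | starting material
2 | methyl 4-bromo-3-(methoxymethoxy)benzoate | COCOc1cc(C(=O)OC)ccc1Br | intermediate
3 | [4-bromo-3-(methoxymethoxy)phenyl]methanol | COCOc1cc(CO)ccc1Br | intermediate
4 | 1-bromo-4-{[(4-methoxybenzyl)oxy]methyl}-2-(methoxymethoxy)benzene | COCOc1cc(COCc2ccc(OC)cc2)ccc1Br | intermediate
5 | tert-butyl bromoacetate | CC(C)(C)OC(=O)CBr | starting material
6 | (2-tert-butoxy-2-oxoethyl)zinc bromide | CC(C)(C)OC(=O)C[Zn]Br | intermediate (not isolated)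
7 | tert-butyl 2-[4-{[(4-methoxybenzyl)oxy]methyl}-2-(methoxymethoxy)phenyl]acetate | COCOc1cc(COCc2ccc(OC)cc2)ccc1CC(=O)OC(C)(C)C | intermediate
8 | formaldehyde (charged as paraformaldehyde) | C=O | starting material
9 | tert-butyl 3-hydroxy-2-[4-{[(4-methoxybenzyl)oxy]methyl}-2-(methoxymethoxy)phenyl]propanoate (racemic) | COCOc1cc(COCc2ccc(OC)cc2)ccc1C(CO)C(=O)OC(C)(C)C | intermediate (not isolated)
10 | tert-butyl 2-[4-{[(4-methoxybenzyl)oxy]methyl}-2-(methoxymethoxy)phenyl]prop-2-enoate | COCOc1cc(COCc2ccc(OC)cc2)ccc1C(=C)C(=O)OC(C)(C)C | intermediate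
11 | 2-[4-{[(4-methoxybenzyl)oxy]methyl}-2-(methoxymethoxy)phenyl]prop-2-en-1-ol | COCOc1cc(COCc2ccc(OC)cc2)ccc1C(=C)CO | intermediate
12 | tert-butyl({2-[4-{[(4-methoxybenzyl)oxy]methyl}-2-(methoxymethoxy)phenyl]prop-2-en-1-yl}oxy)diphenylsilane | COCOc1cc(COCc2ccc(OC)cc2)ccc1C(=C)CO[Si](c1ccccc1)(c1ccccc1)C(C)(C)C | intermediate
13 | [4-(3-{[tert-butyl(diphenyl)silyl]oxy}prop-1-en-2-yl)-3-(methoxymethoxy)phenyl]methanol | COCOc1cc(CO)ccc1C(=C)CO[Si](c1ccccc1)(c1ccccc1)C(C)(C)C | intermediate
14 | 4-(3-{[tert-butyl(diphenyl)silyl]oxy}prop-1-en-2-yl)-3-(methoxymethoxy)benzyl 3-methylbutanoate | COCOc1cc(COC(=O)CC(C)C)ccc1C(=C)CO[Si](c1ccccc1)(c1ccccc1)C(C)(C)C | intermediate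
15 | 4-(3-{[tert-butyl(diphenyl)silyl]oxy}prop-1-en-2-yl)-3-[(trimethylsilyl)oxy]benzyl 3-methylbutanoate | C[Si](C)(C)Oc1cc(COC(=O)CC(C)C)ccc1C(=C)CO[Si](c1ccccc1)(c1ccccc1)C(C)(C)C | intermediate (not isolated)
16 | 4-(3-{[tert-butyl(diphenyl)silyl]oxy}prop-1-en-2-yl)-3-hydroxybenzyl 3-methylbutanoate | Oc1cc(COC(=O)CC(C)C)ccc1C(=C)CO[Si](c1ccccc1)(c1ccccc1)C(C)(C)C | intermediate
17 | 2-(3-{[tert-butyl(diphenyl)silyl]oxy}prop-1-en-2-yl)-5-{[(3-methylbutanoyl)oxy]methyl}phenyl (2Z)-2-methylbut-2-enoate | C/C=C(/C)C(=O)Oc1cc(COC(=O)CC(C)C)ccc1C(=C)CO[Si](c1ccccc1)(c1ccccc1)C(C)(C)C | intermediate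
18 | 2-(3-hydroxyprop-1-en-2-yl)-5-{[(3-methylbutanoyl)oxy]methyl}phenyl (2Z)-2-methylbut-2-enoate | C/C=C(/C)C(=O)Oc1cc(COC(=O)CC(C)C)ccc1C(=C)CO | intermediate
19 | 2-[(2S)-2-(hydroxymethyl)oxiran-2-yl]-5-{[(3-methylbutanoyl)oxy]methyl}phenyl (2Z)-2-methylbut-2-enoate | C/C=C(/C)C(=O)Oc1cc(COC(=O)CC(C)C)ccc1[C@]1(CO)CO1 | intermediate
20 | 2-[(2R)-2-(acetoxymethyl)oxiran-2-yl]-5-{[(3-methylbutanoyl)oxy]methyl}phenyl (2Z)-2-methylbut-2-enoate (CNP0212475.1) | C/C=C(/C)C(=O)Oc1cc(COC(=O)CC(C)C)ccc1[C@]1(COC(C)=O)CO1 | target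

**Step count and risks**
Total steps: 14. Longest linear sequence: 14 steps (1 → 20); 5 and 8 enter in steps 4 and 5.

The three steps most likely to fail:

Step 13 (asymmetric epoxidation). The risks are a modest ee for a 2-aryl allylic alcohol with a bulky ortho substituent, titanium-induced opening of the tertiary benzylic epoxide, and a shift of the angeloyl group from the phenol oxygen to the neighbouring titanium alkoxide. The fallback sets out from 18 and removes the free hydroxyl from the stereo-determining step. Acetylation (Ac2O, pyridine, CH2Cl2, 0 °C) gives the allyl acetate 2-[3-(acetyloxy)prop-1-en-2-yl]-5-{[(3-methylbutanoyl)oxy]methyl}phenyl (2Z)-2-methylbut-2-enoate F4. F4 is then epoxidised by a reagent-controlled Shi dioxirane epoxidation (carbohydrate-derived lactam ketone of the type developed for 1,1-disubstituted terminal olefins, Oxone, K2CO3/AcOH buffer at pH 8–9, DME–H2O, 0 °C), which does not attack the electron-poor angelate alkene. This returns to the route at the target 20. Which catalyst antipode gives the (R)-epoxide is not predicted here and must be fixed by a pilot run against material from steps 13–14; the ee would be polished by preparative chiral HPLC if needed.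

Step 5 (aldol condensation). The risks are sluggish enolisation of an electron-rich, ortho-substituted tert-butyl arylacetate by carbonate, double hydroxymethylation, and Michael dimerisation or polymerisation of the acrylate at 80 °C. The fallback sets out from 7 and makes the same C8–C9 bond by a low-temperature Mannich reaction. The lithium enolate (LiHMDS, THF, −78 °C) is aminomethylated with Eschenmoser's salt to give the Mannich base tert-butyl 3-(dimethylamino)-2-[4-{[(4-methoxybenzyl)oxy]methyl}-2-(methoxymethoxy)phenyl]propanoate F1. Quaternisation (MeI, MeCN, rt) gives the ammonium salt 3-tert-butoxy-2-[4-{[(4-methoxybenzyl)oxy]methyl}-2-(methoxymethoxy)phenyl]-N,N,N-trimethyl-3-oxopropan-1-aminium iodide F2. E1cB elimination of F2 with aqueous NaHCO3/CH2Cl2 at rt returns to the route at 10.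

Step 11 (angeloylation). The risks are Z → E isomerisation to the tiglate and slow acylation of the hindered phenol without a nucleophilic catalyst. The fallback sets out from 16 and builds the Z-alkene on the ester instead of transferring a preformed angeloyl group. Esterification with 2-[bis(2,2,2-trifluoroethoxy)phosphoryl]propanoic acid (EDC·HCl, CH2Cl2, 0 °C) gives the phosphonate 2-(3-{[tert-butyl(diphenyl)silyl]oxy}prop-1-en-2-yl)-5-{[(3-methylbutanoyl)oxy]methyl}phenyl 2-[bis(2,2,2-trifluoroethoxy)phosphoryl]propanoate F3. Still–Gennari olefination of F3 with acetaldehyde (KHMDS, 18-crown-6, THF, −78 °C) gives the Z-trisubstituted enoate and returns to the route at 17.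

**Further compounds**
F1 | step 5 | tert-butyl 3-(dimethylamino)-2-[4-{[(4-methoxybenzyl)oxy]methyl}-2-(methoxymethoxy)phenyl]propanoate (racemic) | COCOc1cc(COCc2ccc(OC)cc2)ccc1C(CN(C)C)C(=O)OC(C)(C)C
F2 | step 5 | 3-tert-butoxy-2-[4-{[(4-methoxybenzyl)oxy]methyl}-2-(methoxymethoxy)phenyl]-N,N,N-trimethyl-3-oxopropan-1-aminium iodide (racemic) | COCOc1cc(COCc2ccc(OC)cc2)ccc1C(C[N+](C)(C)C)C(=O)OC(C)(C)C.[I-]
F3 | step 11 | 2-(3-{[tert-butyl(diphenyl)silyl]oxy}prop-1-en-2-yl)-5-{[(3-methylbutanoyl)oxy]methyl}phenyl 2-[bis(2,2,2-trifluoroethoxy)phosphoryl]propanoate (racemic) | CC(C(=O)Oc1cc(COC(=O)CC(C)C)ccc1C(=C)CO[Si](c1ccccc1)(c1ccccc1)C(C)(C)C)P(=O)(OCC(F)(F)F)OCC(F)(F)F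
F4 | step 13 | 2-[3-(acetyloxy)prop-1-en-2-yl]-5-{[(3-methylbutanoyl)oxy]methyl}phenyl (2Z)-2-methylbut-2-enoate | C/C=C(/C)C(=O)Oc1cc(COC(=O)CC(C)C)ccc1C(=C)COC(C)=O
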